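**Retrosynthetic overview**
1. Core locants used throughout are those of 8-azabicyclo[4.3.1]decane: C1 quaternary bridgehead, C2=C3 the later tetrasubstituted alkene, C6 bridgehead CH, N8, C10 the one-carbon bridge. Ring A is the cyclopentene on C2–C3 and ring B the ester cyclopentane on C1–C2.
2. Target ⇐ desilylation and syn-hydrogenation of a tetracyclic dienoate, which sets both ring B stereocenters. Side chain ⇐ HWE olefination and CBS reduction of a C10 aldehyde.
3. Quaternary C10 ⇐ one-carbon homologation of the bridging ketone, then hydroxymethylation with formaldehyde.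
4. Ring B ⇐ intramolecular aldol condensation of an ester arm. Ring A ⇐ carbonylative Stille coupling and Nazarov cyclisation of an enol triflate.
5. Azabicyclic core ⇐ double Mannich of a 2-substituted cycloheptane-1,3-dione, with the enantiomers separated. Ring order: seven-membered ring (bought) → piperidine → ring A → ring B.

Assumption: small atom-donating reagents are given by name and SMILES on the reagent line and carry no number; building blocks that bring two or more skeletal carbons are numbered.

**Route**

Step 1
Reactants: 1 cycloheptane-1,3-dione; 2 methyl acrylate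
Product: 3 methyl 3-(2,7-dioxocycloheptyl)propanoate
Conditions: DBU (0.2 equiv), MeCN, 50 °C
Reagents that add atoms: none
Why: Michael addition of the doubly activated dione C–H to the acrylate gives the C-alkylated dione, and no stereocenter is formed.

Step 2
Reactants: 3 methyl 3-(2,7-dioxocycloheptyl)propanoate
Product: 5 racemic bicyclic amino diketone, via mono-Mannich base 4 (not isolated)
Conditions: MeNH2 (40% aq., 1.1 equiv), CH2O (37% aq., 2.2 equiv), AcOH, MeOH, 65 °C
Reagents that add atoms: methylamine (CN); formaldehyde (C=O)
Why: Double Mannich annulation: the dione carbon is aminomethylated first and the tethered N-methyliminium is then trapped by the enol of one ketone, a closure that can only give the cis-bridged piperidine, so C1 and C6 are set relative to each other and the product is racemic.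

Step 3
Reactants: 5 racemic bicyclic amino diketone
Product: 6 (1S,6S)-amino diketone
Conditions: preparative SFC, amylose tris(3,5-dimethylphenylcarbamate) column, CO2/MeOH with 0.1% Et2NH
Reagents that add atoms: none
Why: Resolution by chromatography on a chiral stationary phase separates the enantiomers of the rigid amino diketone, and the (1S,6S) antipode (to be confirmed by X-ray analysis of a salt) has the bridgehead configuration of the target.

Step 4
Reactants: 6 (1S,6S)-amino diketone
Product: 7 enol triflate
Conditions: KN(SiMe3)2, THF, −78 °C; then PhNTf2, −78 to 0 °C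
Reagents that add atoms: N-phenylbis(trifluoromethanesulfonimide) (O=S(=O)(N(c1ccccc1)S(=O)(=O)C(F)(F)F)C(F)(F)F)
Why: Kinetic enolate O-triflation: the C10 ketone cannot enolise (one α-carbon is quaternary, the other a bridgehead) and the C2 ketone has only the C3 methylene, so a single enol triflate forms.

Step 5
Reactants: 7 enol triflate; 8 tributyl(vinyl)stannane
Product: 9 divinyl ketone
Conditions: CO (1 atm), Pd(PPh3)4 (5 mol%), LiCl, THF, 55 °C
Reagents that add atoms: carbon monoxide ([C-]#[O+])
Why: Carbonylative Stille coupling: oxidative addition of the enol triflate, CO insertion and vinyl transfer from tin give the cross-conjugated divinyl ketone.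

Step 6
Reactants: 9 divinyl ketone
Product: 10 tricyclic enone
Conditions: TfOH (5 equiv), ClCH2CH2Cl, 0 °C to rt
Reagents that add atoms: none
Why: Nazarov cyclisation: acid-promoted 4π conrotatory closure bonds the vinyl terminus to C3 and loss of the C3 proton leaves the tetrasubstituted C2=C3 enone, so no new stereocenter remains.

Step 7
Reactants: 10 tricyclic enone
Product: 12 tetracyclic keto dienoate, via aldol adduct 11 (not isolated)
Conditions: NaOMe (0.5 equiv), MeOH, 65 °C
Reagents that add atoms: none
Why: Intramolecular aldol condensation: the ester α-carbon of the C1 arm adds to the ring A ketone to close five-membered ring B (the competing Claisen mode would need a seven-membered ring) and E1cB loss of water gives the conjugated dienoate.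

Step 8
Reactants: 12 tetracyclic keto dienoate
Product: 14 C10 aldehyde (epimer mixture at C10), via enol ether 13 (not isolated)
Conditions: Ph3P(Cl)CH2OMe, KOtBu, THF, 0 to 50 °C; then 2 M HCl, THF, rt
Reagents that add atoms: (methoxymethyl)triphenylphosphonium chloride (COC[P+](c1ccccc1)(c1ccccc1)c1ccccc1.[Cl-]); water (O)
Why: Wittig methoxymethylenation of the only ketone and hydrolysis of the enol ether amount to a one-carbon homologation, and the C10 configuration is left open because this carbon is enolised in the next step.

Step 9
Reactants: 14 C10 aldehyde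
Product: 15 hydroxymethyl aldehyde
Conditions: CH2O (37% aq., 1.5 equiv), K2CO3 (0.2 equiv), MeOH, 0 °C to rt
Reagents that add atoms: formaldehyde (C=O)
Why: Crossed aldol addition (hydroxymethylation) of the aldehyde enolate to formaldehyde creates quaternary C10; formaldehyde is expected to enter from the face over the C2–C5 bridge, which has an sp2 carbon next to the bridgehead and so fewer syn-axial hydrogens than the piperidine face, placing CH2OH as in the target.

Step 10
Reactants: 15 hydroxymethyl aldehyde; 16 diethyl (2-oxobutyl)phosphonate
Product: 17 (E)-enone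
Conditions: Ba(OH)2·8H2O, THF/H2O (40:1), rt
Reagents that add atoms: none
Why: Horner–Wadsworth–Emmons olefination of the neopentyl aldehyde with the β-keto phosphonate gives the (E)-enone that holds all five side-chain carbons.

Step 11
Reactants: 17 (E)-enone
Product: 18 (S)-allylic alcohol
Conditions: (R)-2-methyl-CBS-oxazaborolidine (0.5 equiv), catecholborane (3 equiv), toluene, −78 °C
Reagents that add atoms: none
Why: Corey–Bakshi–Shibata reduction: the (R)-oxazaborolidine binds the enone with the alkenyl group as the large substituent and delivers hydride to give the (S)-carbinol under reagent control.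

Step 12
Reactants: 18 (S)-allylic alcohol
Product: 19 bis-TBS ether
Conditions: TBSOTf (2.5 equiv), 2,6-lutidine, CH2Cl2, −78 to 0 °C
Reagents that add atoms: tert-butyldimethylsilyl trifluoromethanesulfonate (CC(C)(C)[Si](C)(C)OS(=O)(=O)C(F)(F)F)
Why: Silyl ether formation masks both hydroxyls so that neither can steer the hydrogenation catalyst and puts a bulky group under the face of ring B that must stay closed.

Step 13
Reactants: 19 bis-TBS ether
Product: 21 bis-TBS ether of the target, via side-chain-saturated dienoate 20 (not isolated)
Conditions: H2 (60 bar), 5% Rh/Al2O3, EtOAc/AcOH (10:1), rt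
Reagents that add atoms: none
Why: Heterogeneous catalytic hydrogenation saturates the disubstituted side-chain alkene first and then adds H2 syn to the enoate C=C from the face opposite the silyloxymethyl group on C10, which sets both ring B stereocenters cis as in the target, while the isolated tetrasubstituted C2=C3 alkene is too hindered to be reduced.

Step 14
Reactants: 21 bis-TBS ether of the target
Product: 22 target CNP0291564.1
Conditions: HF·pyridine, THF/pyridine, 0 °C to rt
Reagents that add atoms: none
Why: Fluoride-driven cleavage of both silyl ethers (Si–F bond formation) frees the two alcohols under conditions that leave the ester and its α-stereocenter untouched.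

**Compound list**
1 | cycloheptane-1,3-dione | O=C1CCCCC(=O)C1 | starting material
2 | methyl acrylate | C=CC(=O)OC | starting material
3 | methyl 3-(2,7-dioxocycloheptyl)propanoate | COC(=O)CCC1C(=O)CCCCC1=O | intermediate
4 | mono-Mannich base: methyl 3-{1-[(methylamino)methyl]-2,7-dioxocycloheptyl}propanoate (achiral) | COC(=O)CCC1(CNC)C(=O)CCCCC1=O | intermediate
5 | racemic bicyclic amino diketone: methyl 3-(8-methyl-2,10-dioxo-8-azabicyclo[4.3.1]decan-1-yl)propanoate, 1:1 mixture of (1S,6S) and (1R,6R) | O=C1[C@H]2CCCC(=O)[C@]1(CCC(=O)OC)CN(C)C2.O=C1[C@@H]2CCCC(=O)[C@@]1(CCC(=O)OC)CN(C)C2 | intermediate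
6 | (1S,6S)-amino diketone: methyl 3-[(1S,6S)-8-methyl-2,10-dioxo-8-azabicyclo[4.3.1]decan-1-yl]propanoate | O=C1[C@H]2CCCC(=O)[C@]1(CCC(=O)OC)CN(C)C2 | intermediate
7 | enol triflate: methyl 3-[(1S,6S)-8-methyl-10-oxo-2-(trifluoromethylsulfonyloxy)-8-azabicyclo[4.3.1]dec-2-en-1-yl]propanoate | O=C1[C@H]2CCC=C(OS(=O)(=O)C(F)(F)F)[C@]1(CCC(=O)OC)CN(C)C2 | intermediate
8 | tributyl(vinyl)stannane | C=C[Sn](CCCC)(CCCC)CCCC | starting material
9 | divinyl ketone: methyl 3-[8-methyl-10-oxo-2-(prop-2-enoyl)-8-azabicyclo[4.3.1]dec-2-en-1-yl]propanoate, bridgeheads as in 6 | O=C1[C@H]2CCC=C(C(=O)C=C)[C@]1(CCC(=O)OC)CN(C)C2 | intermediate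
10 | tricyclic enone: cyclopentenone ring A fused on C2=C3, its C=O bonded to C2; C1 propanoate arm and C10 ketone unchanged; bridgeheads as in 6 | O=C1[C@H]2CCC3=C(C(=O)CC3)[C@]1(CCC(=O)OC)CN(C)C2 | intermediate
11 | aldol adduct: ring B closed from the ester α-carbon to the former ring A carbonyl carbon (tertiary alcohol, β-hydroxy ester, two new centers unassigned) | O=C1[C@H]2CCC3=C4C(O)(CC3)C(C(=O)OC)C[C@]41CN(C)C2 | intermediate
12 | tetracyclic keto dienoate: ring B C=C(CO2Me) conjugated with C2=C3; C10 ketone; bridgeheads as in 6 | O=C1[C@H]2CCC3=C4C(CC3)=C(C(=O)OC)C[C@]41CN(C)C2 | intermediate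
13 | enol ether: C10=CH–OMe in place of the C10 ketone of 12 (E/Z mixture) | COC=C1[C@H]2CCC3=C4C(CC3)=C(C(=O)OC)C[C@]41CN(C)C2 | intermediate
14 | C10 aldehyde: C10 is CH–CHO (epimer mixture at C10) | O=CC1[C@H]2CCC3=C4C(CC3)=C(C(=O)OC)C[C@]41CN(C)C2 | intermediate
15 | hydroxymethyl aldehyde: quaternary C10 with CHO over the piperidine and CH2OH over the C2–C5 bridge | O=C[C@]1(CO)[C@H]2CCC3=C4C(CC3)=C(C(=O)OC)C[C@]41CN(C)C2 | intermediate
16 | diethyl (2-oxobutyl)phosphonate | CCC(=O)CP(=O)(OCC)OCC | starting material
17 | (E)-enone: CHO of 15 turned into (E)-CH=CH–C(=O)Et | CCC(=O)/C=C/[C@]1(CO)[C@H]2CCC3=C4C(CC3)=C(C(=O)OC)C[C@]41CN(C)C2 | intermediate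
18 | (S)-allylic alcohol: (E)-CH=CH–CH(OH)Et with (S) carbinol, free CH2OH | CC[C@H](O)/C=C/[C@]1(CO)[C@H]2CCC3=C4C(CC3)=C(C(=O)OC)C[C@]41CN(C)C2 | intermediate
19 | bis-TBS ether of 18 | CC[C@H](O[Si](C)(C)C(C)(C)C)/C=C/[C@]1(CO[Si](C)(C)C(C)(C)C)[C@H]2CCC3=C4C(CC3)=C(C(=O)OC)C[C@]41CN(C)C2 | intermediate
20 | side-chain-saturated dienoate: 19 with the side-chain C=C reduced and the dienoate intact | CC[C@H](O[Si](C)(C)C(C)(C)C)CC[C@]1(CO[Si](C)(C)C(C)(C)C)[C@H]2CCC3=C4C(CC3)=C(C(=O)OC)C[C@]41CN(C)C2 | intermediate
21 | bis-TBS ether of the target: ring B saturated, both ring B hydrogens cis and on the face away from C10 | CC[C@H](O[Si](C)(C)C(C)(C)C)CC[C@]1(CO[Si](C)(C)C(C)(C)C)[C@H]2CCC3=C4[C@@H](CC3)[C@@H](C(=O)OC)C[C@]41CN(C)C2 | intermediate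
22 | CNP0291564.1: C10 bears CH2OH and the (3S)-3-hydroxypentyl chain, ring B bears CO2Me, N-methyl, all centers as in the given SMILES | CC[C@H](O)CC[C@]1(CO)[C@H]2CCC3=C4[C@@H](CC3)[C@@H](C(=O)OC)C[C@]41CN(C)C2 | target

**Step count and risk**

Total steps: 14. Longest linear sequence: 14 (fully linear from cycloheptane-1,3-dione). Step 3 is a separation and discards half of the material.

The three steps most likely to fail:

Step 8, olefination of the bridging ketone, which sits between a quaternary carbon and a bridgehead. The fallback sets out from 12 and comes back at 14. Dimethylsulfonium methylide (trimethylsulfonium iodide, KN(SiMe3)2, THF, 0 °C) is a much smaller nucleophile than the phosphorus ylide; it adds to the ketone and closes the spiro-epoxide F1. Excess BF3·OEt2 in CH2Cl2 at −78 °C then induces a Meinwald rearrangement by hydride shift to the aldehyde 14.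

Step 9, the face from which the electrophile enters at C10. If formaldehyde enters from the piperidine face instead, the order in which the two C10 substituents are introduced is reversed so that the same preference serves the target. The fallback sets out from 14 and comes back at 20. Michael addition of 14 to acrolein (DBU cat., MeCN, 0 °C) gives the dialdehyde F2 with the three-carbon chain on the piperidine side. Catalytic asymmetric ethylation of the unhindered aldehyde (ZnEt2, Ti(OiPr)4, (1R,2R)-1,2-bis(trifluoromethanesulfonamido)cyclohexane, toluene, −20 °C) gives the (S)-hydroxy aldehyde F3. NaBH4 in MeOH at 0 °C reduces the neopentyl aldehyde to the diol F4. TBSOTf with 2,6-lutidine gives 20, which is hydrogenated to 21 under the conditions of step 13.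

Step 13, reduction of a tetrasubstituted enoate inside a conjugated diene with the right face selectivity. Possible failures are 1,4-addition of hydrogen, alkene migration, or no reaction. The fallback sets out from 19 and comes back at 21. Ligand-controlled copper hydride conjugate reduction (Cu(OAc)2 5 mol%, (R)-DTBM-SEGPHOS or its antipode, whichever matches the substrate bias, polymethylhydrosiloxane, tBuOH, toluene, rt) delivers hydride to the β-carbon of the enoate; kinetic protonation of the resulting ketene acetal from the open face gives the saturated ester F5 with the side-chain alkene intact. H2 (1 atm) with RhCl(PPh3)3 in toluene then saturates only the disubstituted alkene and gives 21.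

Further compounds
F1 | step 8 | spiro-epoxide: C10 of 12 as a spiro-oxirane (C10–O–CH2), epoxide configuration unassigned | C1OC13[C@H]2CCC4=C5C(CC4)=C(C(=O)OC)C[C@]53CN(C)C2
F2 | step 9 | dialdehyde: quaternary C10 with CHO over the C2–C5 bridge and a 3-oxopropyl chain over the piperidine | O=CCC[C@]1(C=O)[C@H]2CCC3=C4C(CC3)=C(C(=O)OC)C[C@]41CN(C)C2
F3 | step 9 | (S)-hydroxy aldehyde: C10 with CHO and the (3S)-3-hydroxypentyl chain | CC[C@H](O)CC[C@]1(C=O)[C@H]2CCC3=C4C(CC3)=C(C(=O)OC)C[C@]41CN(C)C2
F4 | step 9 | diol: C10 with CH2OH and the (3S)-3-hydroxypentyl chain, dienoate intact | CC[C@H](O)CC[C@]1(CO)[C@H]2CCC3=C4C(CC3)=C(C(=O)OC)C[C@]41CN(C)C2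
F5 | step 13 | saturated ester: ring B reduced as in 21, side-chain (E)-alkene intact, bis-TBS | CC[C@H](O[Si](C)(C)C(C)(C)C)/C=C/[C@]1(CO[Si](C)(C)C(C)(C)C)[C@H]2CCC3=C4[C@@H](CC3)[C@@H](C(=O)OC)C[C@]41CN(C)C2
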